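Slowing comes first, so watch the substrate. In the violet run it reads 29% at 10.0 s and 9% at 20.0 s, an average loss constant of 0.117 s⁻¹, with the substrate falling by a factor of 3.22 over that stretch.

| setting | violet | grey | Monday's | Wednesday's | Saturday's | Thursday's |
|---|---|---|---|---|---|---|
| substrate | 0.050 M | 0.050 M | 0.050 M | 0.050 M | 0.050 M | 0.050 M |
| enzyme | 0.29 µM | 0.96 µM | 0.20 µM | 0.30 µM | 0.40 µM | 0.60 µM |
| remark | run made earlier | run made earlier |  |  |  |  |
| time |  |  | 3.0 min | 3.0 min | 3.0 min | 3.0 min |

- violet (time / s: target / %, uncatalysed product / %, substrate / %): 10.0: 18, 54, 29; 12.0: 20, 58, 25; 20.0: 24, 68, 9; 30.0: 26, 75, 0; 50.0: 26, 72, 2; 90.0: 25, 72, 0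
- grey (time / s: target / %, uncatalysed product / %, substrate / %): 15.0: 49, 44, 5; 30.0: 56, 46, 0; 50.0: 53, 46, 0; 60.0: 53, 47, 1; 80.0: 54, 45, 3; 90.0: 51, 46, 0

(standard deviation of a reading: 1.5 percentage points)

- "hardly changes" means that all values lie within two and a half points (for a concentration: within two and a half percent of the largest)

- share of target in all that became target or uncatalysed product for Monday's, Wednesday's, Saturday's, Thursday's, in this order
- how the row runs (rises all the way / falls, then rises / rises, then falls / hardly changes / falls all the way)

Does that slowing shift the split between the routes? Look at the violet run. Target over uncatalysed product reads 0.333 at 10.0 s and 0.352 on the plateau, close for readings with a scatter of 1.5 percentage points. These are running totals, so they can't show that the two rates slow alike, but they let you freeze the whole-run ratio and ask how it goes with the enzyme charge E.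

My reckoning carries one quantity, the split b: target formed per unit of uncatalysed product, per µM of enzyme, a selectivity factor. With T and U the amounts of target and uncatalysed product at the end of a run:

T / U = b·E

share = bE / (1 + bE)

The violet plateau gives b = 1.21 µM⁻¹. The grey plateau, a different flask, gives 1.21 µM⁻¹.

Sharing out the violet loss constant in that ratio, I estimate that the uncatalysed route alone halves the substrate every 8.01 s, and your 3.0 min is far longer than that. So you expect the substrate to be used up, and the share runs from 19.5% at 0.20 µM to 42.1% at 0.60 µM, rising throughout.

The forecast, on the ground that “the ratio is proportional to enzyme”, takes 1.22 per µM where I take 1.21 µM⁻¹. It gives 19.6%, 26.8%, 32.8%, 42.3%: rises all the way.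

The flasks give 19.0%, 26.0%, 31.9%, 41.3%: rises all the way.

    substrate + enzyme → target + enzyme, rate k1*[substrate]*[enzyme]/(1 + ([substrate]/Km1)) (0.146 M, k = 1.21 × 10⁵ M⁻¹ s⁻¹)
    substrate → uncatalysed product (k = 0.0885 s⁻¹)

Monday's share returns b = 1.17 µM⁻¹, and Thursday's share returns 1.17 µM⁻¹. Put on Thursday's flask, the b from the earlier runs gives 42.1% against the simulated 41.3%. At the start of Monday's flask, the step to uncatalysed product uses substrate 4.9 times as fast as the step to target. Over the whole of Monday's run it makes 4.26 times as much product as the step to target.

The runs are simulated on assumed constants; scatter was added.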